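Set beside a twin charged with 0.0013 M of second reagent instead of 5.00 mM, Tuesday's closed flask looks nearly the same, and I asked why the two should end apart.

all flasks: second reagent 5.00 mM; third reagent 7.00 mM
- Monday's: starting material 0.010 M; partner 0.0180 M; one stirred flow tank at steady state, fed with the mixture as stated, mean residence time 8.0 d
- Saturday's: starting material 0.010 M (fed, over 8.00 d); partner 0.0180 M; all but starting material at the start; starting material goes in evenly over 8.00 d, the run ends at 8.0 d; time 8.0 d
- Tuesday's: starting material 0.010 M; partner 0.0180 M; a closed flask charged with all of it at once and left for 8.0 d; time 8.0 d
- Sunday's: starting material 0.010 M; partner 0.0180 M (fed, over 8.00 d); a stirred flask in which partner is dosed at a steady rate over 8.00 d without added volume, worked up at 8.0 d; time 8.0 d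

    third reagent + intermediate B ⇌ target (K1 = 780 M⁻¹, k1 = 7.3 M⁻¹ h⁻¹)
    partner → decomposition product (k2 = 2.5 × 10⁻⁵ h⁻¹)
    second reagent + intermediate A → intermediate B (k3 = 3.9 M⁻¹ h⁻¹)
    starting material + partner → intermediate A (k4 = 32 M⁻¹ h⁻¹)

- the stated concentrations are those of everything mixed, before any reaction; amounts are the same in each set-up
- the feed brings no volume worth counting
- run time (Saturday's): 8.0 d

1. the set-up with the highest amount of intermediate A at the outlet or at the end, in percent of the starting material put in ("none" if the first two lie within 2 percentage points) (Monday's / Saturday's / Tuesday's / Sunday's / none)
2. amount of intermediate A at the outlet or at the end, in percent of the starting material put in, Monday's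
3. amount of intermediate A at the outlet or at the end, in percent of the starting material put in, Saturday's
4. amount of intermediate A at the outlet or at the end, in percent of the starting material put in, Tuesday's
5. amount of intermediate A at the outlet or at the end, in percent of the starting material put in, Sunday's

I counted in fractions of the starting material charged. In Tuesday's flask the starting material had a half-life of 0.050 d against the partner, far shorter than the run, so I took it as turned into intermediate A early. The partner's own decay, with a half-life of 1200 d, was far slower than the run. The second reagent then took intermediate A one for one, and nothing downstream gave intermediate A back. With e equivalents of it, the second reagent was the limiting reagent of that step: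

e = 0.500

f = one − e = 50.0%

I called f the uncovered share: the part of the charge that the second reagent cannot reach, as long as e stays below one. Control changes hands at a crossing, from the rate of that step to this ratio, and the time scale of the crossing comes from the intermediate A that outlasts the second reagent:

τ = one / (3.9 M⁻¹ h⁻¹ × f × 0.010 M) = 2.14 d

τ was shorter than Tuesday's run, so the run lay past the crossing. There the ratio of second reagent to intermediate A falls from e as exp(−t/τ):

Tuesday's: f + f·e·exp(−t/τ) = 50.6%

The twin's smaller e gives it a larger f, so I expected the two to part by their charges. For Monday's tank, with mean residence time θ, I held intermediate A at f in the balance of the second reagent: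

Monday's: f + e / (one + θ/τ) = 60.5%

I left the two dosed flasks unreckoned.

The forecast named Monday's, with 57.5% there, 50.8% for Saturday's, 50.6% for Tuesday's and 52.5% for Sunday's, noting that “the equilibrium step does not feed back on A”. Its Monday's figure differs from mine.

The simulation put Monday's first at 57.5%, with Saturday's 54.5%, Sunday's 52.5% and Tuesday's 50.6%. The forecast's choice would have failed had another set-up come first, or had the first two lain within 2 percentage points; Monday's stood 3 points above Saturday's. Tuesday's flask stood 0.60 points above f, with 1.3% of its second reagent left. The twin, by the same reckoning, has f = 87.0%, and its run left 0.14% of its second reagent and ended with 87.0% as intermediate A.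

All constants come from no measurement; the result is computed.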